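The route cuts the vinylogous-ester dihydrofuran ring (O1, C2, C3, C3a, C7a) of the tetrahydrobenzofuranone at C3a–C3 and O1–C7a. In one operation a lithiated 1,5-dimethoxycyclohexa-1,4-diene, a symmetric 1,3-dione equivalent, opens a chiral terminal epoxide at CH2, and aqueous acid unmasks the dione and condenses the C2 hydroxyl onto it. Ring and C3a–C3 bond thus arise together, while C2 and C1' are carried in unchanged. The precursor is the (2S,1'S) epoxide with O1' capped as a tert-butyldimethylsilyl ether and the chain end as a tert-butyldiphenylsilyl ether, made from nerol by chain extension, Sharpless epoxidation and Payne-type hydrolysis. Late enolate hydroxylation sets C5, and oxidation gives the acid.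

Key step: step 14

Remark: atom labels follow benzofuranone numbering (O1, C2, C3, C3a, C4 to C7, C7a; side chain from C1'). The O1' cap is tert-butyldimethylsilyl because it must survive the aqueous acid of step 14 and should be slow to move to the neighbouring C2 alkoxide.

Assumption: the sense of induction of the oxaziridine in step 15 is taken from its behaviour with other ketone enolates; the antipodal reagent would be used if this cyclic enolate responds the other way.

Step 1
Reactants: 1 nerol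
Product: 2 neryl tert-butyldimethylsilyl ether
Conditions: TBSCl, imidazole, CH2Cl2, 0 °C to rt
Reagents that add atoms: tert-butyldimethylsilyl chloride, CC(C)(C)[Si](C)(C)Cl
Why: Standard silylation of a primary allylic alcohol masks the C1 hydroxyl with a group that can later be removed in the presence of a tert-butyldiphenylsilyl ether.

Step 2
Reactants: 2 neryl tert-butyldimethylsilyl ether
Product: 3 (2E,6Z)-8-[(tert-butyldimethylsilyl)oxy]-2,6-dimethylocta-2,6-dien-1-ol
Conditions: SeO2 (0.3 equiv), t-BuOOH (3 equiv), salicylic acid (0.1 equiv), CH2Cl2, 0 °C to rt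
Reagents that add atoms: tert-butyl hydroperoxide, CC(C)(C)OO; selenium dioxide, O=[Se]=O (catalytic oxygen carrier)
Why: Riley allylic oxidation (ene reaction, then [2,3]-sigmatropic shift) attacks the more electron-rich terminal olefin at the methyl trans to the chain and should give the (E)-allylic alcohol, the allylic silyl ether deactivating the C2=C3 olefin.

Step 3
Reactants: 3 (2E,6Z)-8-[(tert-butyldimethylsilyl)oxy]-2,6-dimethylocta-2,6-dien-1-ol
Product: 4 (2Z,6E)-8-bromo-3,7-dimethylocta-2,6-dien-1-yl tert-butyldimethylsilyl ether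
Conditions: CBr4, PPh3, CH2Cl2, 0 °C
Reagents that add atoms: carbon tetrabromide, BrC(Br)(Br)Br
Why: Appel bromination converts the primary allylic alcohol into the bromide by SN2 at CH2 under neutral conditions that leave the silyl ether and both olefin geometries untouched.

Step 4
Reactants: 4 (2Z,6E)-8-bromo-3,7-dimethylocta-2,6-dien-1-yl tert-butyldimethylsilyl ether
Product: 5 (4E,8Z)-10-[(tert-butyldimethylsilyl)oxy]-4,8-dimethyldeca-4,8-dienenitrile
Conditions: MeCN (5 equiv), n-BuLi (4.5 equiv), THF, −78 °C; then 4, −78 to −40 °C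
Reagents that add atoms: acetonitrile, CC#N
Why: SN2 alkylation of lithioacetonitrile by the primary allylic bromide adds the two-carbon nitrile unit, an excess of the anion suppressing dialkylation.

Step 5
Reactants: 5 (4E,8Z)-10-[(tert-butyldimethylsilyl)oxy]-4,8-dimethyldeca-4,8-dienenitrile
Product: 6 (4E,8Z)-10-[(tert-butyldimethylsilyl)oxy]-4,8-dimethyldeca-4,8-dienal
Conditions: i-Bu2AlH (1.2 equiv), CH2Cl2, −78 °C; then aq. tartaric acid, 0 °C
Reagents that add atoms: water, O
Why: Partial reduction of the nitrile by the aluminium hydride stops at the N-aluminio aldimine, which hydrolyses on work-up to the aldehyde.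

Step 6
Reactants: 6 (4E,8Z)-10-[(tert-butyldimethylsilyl)oxy]-4,8-dimethyldeca-4,8-dienal, 7 ethyl 2-(triphenylphosphoranylidene)propanoate
Product: 8 ethyl (2E,6E,10Z)-12-[(tert-butyldimethylsilyl)oxy]-2,6,10-trimethyldodeca-2,6,10-trienoate
Conditions: 7 (1.3 equiv), CH2Cl2, rt to 40 °C
Reagents that add atoms: none
Why: Wittig olefination with a stabilised α-methyl ylide is governed by the more stable oxaphosphetane and should give the (E)-trisubstituted enoate.

Step 7
Reactants: 8 ethyl (2E,6E,10Z)-12-[(tert-butyldimethylsilyl)oxy]-2,6,10-trimethyldodeca-2,6,10-trienoate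
Product: 9 (2E,6E,10Z)-12-[(tert-butyldimethylsilyl)oxy]-2,6,10-trimethyldodeca-2,6,10-trien-1-ol
Conditions: i-Bu2AlH (2.5 equiv), CH2Cl2, −78 to 0 °C
Reagents that add atoms: none
Why: 1,2-Reduction of the enoate by excess aluminium hydride gives the allylic alcohol without touching the olefins or the silyl ether.

Step 8
Reactants: 9 (2E,6E,10Z)-12-[(tert-butyldimethylsilyl)oxy]-2,6,10-trimethyldodeca-2,6,10-trien-1-ol
Product: 10 (2Z,6E,10E)-1-[(tert-butyldimethylsilyl)oxy]-12-[(tert-butyldiphenylsilyl)oxy]-3,7,11-trimethyldodeca-2,6,10-triene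
Conditions: TBDPSCl, imidazole, DMF, 0 °C to rt
Reagents that add atoms: tert-butyl(chloro)diphenylsilane, CC(C)(C)[Si](Cl)(c1ccccc1)c1ccccc1
Why: Silylation of the primary allylic alcohol installs a chain-end cap that tolerates base, organolithium reagents and dilute aqueous acid.

Step 9
Reactants: 10 (2Z,6E,10E)-1-[(tert-butyldimethylsilyl)oxy]-12-[(tert-butyldiphenylsilyl)oxy]-3,7,11-trimethyldodeca-2,6,10-triene
Product: 11 (2Z,6E,10E)-12-[(tert-butyldiphenylsilyl)oxy]-3,7,11-trimethyldodeca-2,6,10-trien-1-ol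
Conditions: CSA (0.1 equiv), MeOH–CH2Cl2 (1:1), 0 °C
Reagents that add atoms: none
Why: Acid-catalysed methanolysis cleaves the less hindered tert-butyldimethylsilyl ether much faster than the tert-butyldiphenylsilyl ether and so releases only the C1 allylic alcohol.

Step 10
Reactants: 11 (2Z,6E,10E)-12-[(tert-butyldiphenylsilyl)oxy]-3,7,11-trimethyldodeca-2,6,10-trien-1-ol
Product: 12 [(2R,3S)-3-{(3E,7E)-9-[(tert-butyldiphenylsilyl)oxy]-4,8-dimethylnona-3,7-dien-1-yl}-3-methyloxiran-2-yl]methanol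
Conditions: Ti(OiPr)4 (0.2 equiv), D-(−)-diethyl tartrate (0.25 equiv), t-BuOOH (2 equiv, anhydrous), 4 Å molecular sieves, CH2Cl2, −20 °C
Reagents that add atoms: tert-butyl hydroperoxide, CC(C)(C)OO
Why: Katsuki–Sharpless asymmetric epoxidation is directed by the allylic hydroxyl to the C2=C3 olefin only, and the D-(−)-tartrate ligand controls the face of oxygen delivery so that this (2Z)-allylic alcohol should give the (2R,3S)-epoxide.

Step 11
Reactants: 12 [(2R,3S)-3-{(3E,7E)-9-[(tert-butyldiphenylsilyl)oxy]-4,8-dimethylnona-3,7-dien-1-yl}-3-methyloxiran-2-yl]methanol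
Product: 13 (2S,3S,6E,10E)-12-[(tert-butyldiphenylsilyl)oxy]-3,7,11-trimethyldodeca-6,10-diene-1,2,3-triol
Conditions: 0.5 M aq. NaOH, t-BuOH, 70 °C
Reagents that add atoms: water, O
Why: Payne rearrangement to the terminal epoxide followed by hydroxide attack at its CH2 (or direct attack at C2) inverts C2 and leaves C3 untouched, which turns the syn-epoxide into the (2S,3S)-triol with the anti-dioxygenation pattern of the target.

Step 12
Reactants: 13 (2S,3S,6E,10E)-12-[(tert-butyldiphenylsilyl)oxy]-3,7,11-trimethyldodeca-6,10-diene-1,2,3-triol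
Product: 15 (2S,5E,9E)-11-[(tert-butyldiphenylsilyl)oxy]-6,10-dimethyl-2-[(2S)-oxiran-2-yl]undeca-5,9-dien-2-ol, via primary tosylate 14 (not isolated)
Conditions: TsCl (1.05 equiv), Et3N, Bu2SnO (2 mol %), CH2Cl2, 0 °C; then K2CO3, MeOH, 0 °C to rt
Reagents that add atoms: none
Why: Tin-catalysed sulfonylation is selective for the primary hydroxyl of the stannylene acetal, and the C2 alkoxide then displaces the tosylate (3-exo-tet Williamson closure) with retention at C2, the tertiary hydroxyl being too hindered to compete.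

Step 13
Reactants: 15 (2S,5E,9E)-11-[(tert-butyldiphenylsilyl)oxy]-6,10-dimethyl-2-[(2S)-oxiran-2-yl]undeca-5,9-dien-2-ol
Product: 16 tert-butyl({(2S,5E,9E)-11-[(tert-butyldiphenylsilyl)oxy]-6,10-dimethyl-2-[(2S)-oxiran-2-yl]undeca-5,9-dien-2-yl}oxy)dimethylsilane
Conditions: TBSOTf (1.5 equiv), 2,6-lutidine (3 equiv), CH2Cl2, −78 to −20 °C
Reagents that add atoms: tert-butyldimethylsilyl trifluoromethanesulfonate, CC(C)(C)[Si](C)(C)OS(=O)(=O)C(F)(F)F
Why: A silyl triflate with a hindered pyridine base silylates the tertiary alcohol at low temperature faster than it activates the terminal epoxide, giving a cap that resists aqueous acid.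

Step 14
Reactants: 16 tert-butyl({(2S,5E,9E)-11-[(tert-butyldiphenylsilyl)oxy]-6,10-dimethyl-2-[(2S)-oxiran-2-yl]undeca-5,9-dien-2-yl}oxy)dimethylsilane, 17 1,5-dimethoxycyclohexa-1,4-diene
Product: 21 (2S)-2-{(2S,5E,9E)-2-[(tert-butyldimethylsilyl)oxy]-11-[(tert-butyldiphenylsilyl)oxy]-6,10-dimethylundeca-5,9-dien-2-yl}-2,3,6,7-tetrahydro-1-benzofuran-4(5H)-one, via lithiated diene 18 (not isolated), via epoxide-opened adduct 19 (not isolated), via hydroxy dione 20 (not isolated)
Conditions: 17 (1.5 equiv), t-BuLi (1.45 equiv), THF, −78 °C; then 16, THF, −78 to 0 °C; then 1 M aq. HCl–THF, 0 °C to rt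
Reagents that add atoms: water, O
Why: t-BuLi removes a proton from the CH2 flanked by the two methoxy-bearing carbons of 17, and the cyclohexadienyl lithium 18 attacks the unsubstituted epoxide carbon of 16 by SN2 through its central carbon, which forms C3a–C3 and leaves a C2 lithium alkoxide (19 after protonation). Aqueous HCl then hydrolyses both methyl enol ethers to the 2-substituted 1,3-dione 20, whose C2 hydroxyl adds to a ring carbonyl and loses water to give the vinylogous ester 21 (O1–C7a). The closest known reaction types are the alkylation of this lithiated diene with alkyl halides followed by hydrolysis to 2-alkylcyclohexane-1,3-diones, the opening of terminal epoxides by allyl- and pentadienyl-type organolithiums, and the acid cyclodehydration of 2-(2-hydroxyalkyl)-1,3-diones. The dihydrofuran closes by 5-exo-trig attack of oxygen on C7a followed by dehydration; no stereocentre is created, and C2 and C1' are retained because neither of their C–O bonds is broken. The step needs alkylation at the central carbon of the dienyl anion (its usual kinetic site), attack at the epoxide CH2 (the other carbon is shielded by the adjacent quaternary centre, which also offers no β-hydrogen for base-induced isomerisation) and closure through the C2 oxygen only, which the acid-stable silyl cap on O1' enforces; running the opening in THF without a polar additive and quenching cold into acid is meant to keep that silyl group from moving to the new C2 alkoxide. The two carbonyls of 20 are equivalent by symmetry, so the condensation raises no regiochemical question.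

Step 15
Reactants: 21 (2S)-2-{(2S,5E,9E)-2-[(tert-butyldimethylsilyl)oxy]-11-[(tert-butyldiphenylsilyl)oxy]-6,10-dimethylundeca-5,9-dien-2-yl}-2,3,6,7-tetrahydro-1-benzofuran-4(5H)-one
Product: 23 (2S,5R)-2-{(2S,5E,9E)-2-[(tert-butyldimethylsilyl)oxy]-11-[(tert-butyldiphenylsilyl)oxy]-6,10-dimethylundeca-5,9-dien-2-yl}-5-hydroxy-2,3,6,7-tetrahydro-1-benzofuran-4(5H)-one, via lithium enolate 22 (not isolated)
Conditions: LiN(i-Pr)2 (1.15 equiv), THF, −78 °C; then (+)-(2R,8aS)-(camphorsulfonyl)oxaziridine (1.3 equiv), −78 to −40 °C; AcOH quench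
Reagents that add atoms: (+)-(2R,8aS)-(camphorsulfonyl)oxaziridine, CC1(C)[C@@H]2CC[C@]13CS(=O)(=O)N4O[C@@]34C2
Why: Kinetic α'-deprotonation of the vinylogous ester gives the cross-conjugated enolate 22, and Davis oxidation transfers oxygen to C5 under reagent control (C2 and C1' are too remote to bias the faces), the (+)-reagent being chosen by analogy with its sense of induction on other ketone enolates to favour 5R, with the 5S epimer a separable diastereomer.

Step 16
Reactants: 23 (2S,5R)-2-{(2S,5E,9E)-2-[(tert-butyldimethylsilyl)oxy]-11-[(tert-butyldiphenylsilyl)oxy]-6,10-dimethylundeca-5,9-dien-2-yl}-5-hydroxy-2,3,6,7-tetrahydro-1-benzofuran-4(5H)-one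
Product: 24 (2S,5R)-2-[(2S,5E,9E)-2,11-dihydroxy-6,10-dimethylundeca-5,9-dien-2-yl]-5-hydroxy-2,3,6,7-tetrahydro-1-benzofuran-4(5H)-one
Conditions: HF·pyridine, pyridine, THF, 0 °C to rt
Reagents that add atoms: none
Why: Fluoride-mediated desilylation under buffered, mildly acidic conditions cleaves both Si–O bonds while the α-hydroxy ketone, the vinylogous ester and the olefins should be tolerated.

Step 17
Reactants: 24 (2S,5R)-2-[(2S,5E,9E)-2,11-dihydroxy-6,10-dimethylundeca-5,9-dien-2-yl]-5-hydroxy-2,3,6,7-tetrahydro-1-benzofuran-4(5H)-one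
Product: 25 (2E,6E,10S)-10-hydroxy-10-[(2S,5R)-5-hydroxy-4-oxo-2,3,4,5,6,7-hexahydro-1-benzofuran-2-yl]-2,6-dimethylundeca-2,6-dienal
Conditions: TEMPO (0.1 equiv), PhI(OAc)2 (1.1 equiv), CH2Cl2, rt
Reagents that add atoms: none
Why: Oxoammonium (TEMPO) oxidation with PhI(OAc)2 as terminal oxidant is selective for the primary allylic alcohol over the secondary ketol and the tertiary alcohol and stops at the enal.

Step 18
Reactants: 25 (2E,6E,10S)-10-hydroxy-10-[(2S,5R)-5-hydroxy-4-oxo-2,3,4,5,6,7-hexahydro-1-benzofuran-2-yl]-2,6-dimethylundeca-2,6-dienal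
Product: 26 (2E,6E,10S)-10-hydroxy-10-[(2S,5R)-5-hydroxy-4-oxo-2,3,4,5,6,7-hexahydro-1-benzofuran-2-yl]-2,6-dimethylundeca-2,6-dienoic acid
Conditions: NaClO2, NaH2PO4, 2-methyl-2-butene, t-BuOH–H2O, 0 °C to rt
Reagents that add atoms: sodium chlorite, [Na+].[O-]Cl=O
Why: Pinnick oxidation converts the enal into the acid without epimerising C5 or isomerising the olefin, 2-methyl-2-butene scavenging the HOCl that is formed.

Compound list
1 | nerol, (2Z)-3,7-dimethylocta-2,6-dien-1-ol | CC(C)=CCC/C(C)=C\CO | starting material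
2 | tert-butyl{[(2Z)-3,7-dimethylocta-2,6-dien-1-yl]oxy}dimethylsilane | CC(C)=CCC/C(C)=C\CO[Si](C)(C)C(C)(C)C | intermediate
3 | (2E,6Z)-8-[(tert-butyldimethylsilyl)oxy]-2,6-dimethylocta-2,6-dien-1-ol | OC/C(C)=C/CC/C(C)=C\CO[Si](C)(C)C(C)(C)C | intermediate
4 | {[(2Z,6E)-8-bromo-3,7-dimethylocta-2,6-dien-1-yl]oxy}(tert-butyl)dimethylsilane | BrC/C(C)=C/CC/C(C)=C\CO[Si](C)(C)C(C)(C)C | intermediate
5 | (4E,8Z)-10-[(tert-butyldimethylsilyl)oxy]-4,8-dimethyldeca-4,8-dienenitrile | N#CCC/C(C)=C/CC/C(C)=C\CO[Si](C)(C)C(C)(C)C | intermediate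
6 | (4E,8Z)-10-[(tert-butyldimethylsilyl)oxy]-4,8-dimethyldeca-4,8-dienal | O=CCC/C(C)=C/CC/C(C)=C\CO[Si](C)(C)C(C)(C)C | intermediate
7 | ethyl 2-(triphenylphosphoranylidene)propanoate | CCOC(=O)C(C)=P(c1ccccc1)(c1ccccc1)c1ccccc1 | starting material
8 | ethyl (2E,6E,10Z)-12-[(tert-butyldimethylsilyl)oxy]-2,6,10-trimethyldodeca-2,6,10-trienoate | CCOC(=O)/C(C)=C/CC/C(C)=C/CC/C(C)=C\CO[Si](C)(C)C(C)(C)C | intermediate
9 | (2E,6E,10Z)-12-[(tert-butyldimethylsilyl)oxy]-2,6,10-trimethyldodeca-2,6,10-trien-1-ol | OC/C(C)=C/CC/C(C)=C/CC/C(C)=C\CO[Si](C)(C)C(C)(C)C | intermediate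
10 | (2Z,6E,10E)-1-[(tert-butyldimethylsilyl)oxy]-12-[(tert-butyldiphenylsilyl)oxy]-3,7,11-trimethyldodeca-2,6,10-triene | CC(C)(C)[Si](c1ccccc1)(c1ccccc1)OC/C(C)=C/CC/C(C)=C/CC/C(C)=C\CO[Si](C)(C)C(C)(C)C | intermediate
11 | (2Z,6E,10E)-12-[(tert-butyldiphenylsilyl)oxy]-3,7,11-trimethyldodeca-2,6,10-trien-1-ol | CC(C)(C)[Si](c1ccccc1)(c1ccccc1)OC/C(C)=C/CC/C(C)=C/CC/C(C)=C\CO | intermediate
12 | [(2R,3S)-3-{(3E,7E)-9-[(tert-butyldiphenylsilyl)oxy]-4,8-dimethylnona-3,7-dien-1-yl}-3-methyloxiran-2-yl]methanol | C/C(=C\CC[C@]1(C)O[C@@H]1CO)CC/C=C(\C)CO[Si](c1ccccc1)(c1ccccc1)C(C)(C)C | intermediate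
13 | (2S,3S,6E,10E)-12-[(tert-butyldiphenylsilyl)oxy]-3,7,11-trimethyldodeca-6,10-diene-1,2,3-triol | C/C(=C\CC[C@](C)(O)[C@@H](O)CO)CC/C=C(\C)CO[Si](c1ccccc1)(c1ccccc1)C(C)(C)C | intermediate
14 | (2S,3S,6E,10E)-12-[(tert-butyldiphenylsilyl)oxy]-2,3-dihydroxy-3,7,11-trimethyldodeca-6,10-dien-1-yl 4-methylbenzenesulfonate | C/C(=C\CC[C@](C)(O)[C@@H](O)COS(=O)(=O)c1ccc(C)cc1)CC/C=C(\C)CO[Si](c1ccccc1)(c1ccccc1)C(C)(C)C | intermediate (not isolated)
15 | (2S,5E,9E)-11-[(tert-butyldiphenylsilyl)oxy]-6,10-dimethyl-2-[(2S)-oxiran-2-yl]undeca-5,9-dien-2-ol | C/C(=C\CC[C@](C)(O)[C@@H]1CO1)CC/C=C(\C)CO[Si](c1ccccc1)(c1ccccc1)C(C)(C)C | intermediate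
16 | tert-butyl({(2S,5E,9E)-11-[(tert-butyldiphenylsilyl)oxy]-6,10-dimethyl-2-[(2S)-oxiran-2-yl]undeca-5,9-dien-2-yl}oxy)dimethylsilane | C/C(=C\CC[C@](C)(O[Si](C)(C)C(C)(C)C)[C@@H]1CO1)CC/C=C(\C)CO[Si](c1ccccc1)(c1ccccc1)C(C)(C)C | intermediate (key-step precursor)
17 | 1,5-dimethoxycyclohexa-1,4-diene | COC1=CCC=C(OC)C1 | starting material
18 | (2,6-dimethoxycyclohexa-2,5-dien-1-yl)lithium | COC1=CCC=C(OC)C1[Li] | intermediate (not isolated)
19 | (2S,3S,6E,10E)-3-[(tert-butyldimethylsilyl)oxy]-12-[(tert-butyldiphenylsilyl)oxy]-1-(2,6-dimethoxycyclohexa-2,5-dien-1-yl)-3,7,11-trimethyldodeca-6,10-dien-2-ol | C/C(=C\CC[C@](C)(O[Si](C)(C)C(C)(C)C)[C@@H](O)CC1C(OC)=CCC=C1OC)CC/C=C(\C)CO[Si](c1ccccc1)(c1ccccc1)C(C)(C)C | intermediate (not isolated)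
20 | 2-{(2S,3S,6E,10E)-3-[(tert-butyldimethylsilyl)oxy]-12-[(tert-butyldiphenylsilyl)oxy]-2-hydroxy-3,7,11-trimethyldodeca-6,10-dien-1-yl}cyclohexane-1,3-dione | C/C(=C\CC[C@](C)(O[Si](C)(C)C(C)(C)C)[C@@H](O)CC1C(=O)CCCC1=O)CC/C=C(\C)CO[Si](c1ccccc1)(c1ccccc1)C(C)(C)C | intermediate (not isolated)
21 | (2S)-2-{(2S,5E,9E)-2-[(tert-butyldimethylsilyl)oxy]-11-[(tert-butyldiphenylsilyl)oxy]-6,10-dimethylundeca-5,9-dien-2-yl}-2,3,6,7-tetrahydro-1-benzofuran-4(5H)-one | C/C(=C\CC[C@](C)(O[Si](C)(C)C(C)(C)C)[C@@H]1CC2=C(CCCC2=O)O1)CC/C=C(\C)CO[Si](c1ccccc1)(c1ccccc1)C(C)(C)C | intermediate (key-step product)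
22 | lithium cross-conjugated enolate of 21 (O4–Li, C4=C5) | C/C(=C\CC[C@](C)(O[Si](C)(C)C(C)(C)C)[C@@H]1CC2=C(CCC=C2O[Li])O1)CC/C=C(\C)CO[Si](c1ccccc1)(c1ccccc1)C(C)(C)C | intermediate (not isolated)
23 | (2S,5R)-2-{(2S,5E,9E)-2-[(tert-butyldimethylsilyl)oxy]-11-[(tert-butyldiphenylsilyl)oxy]-6,10-dimethylundeca-5,9-dien-2-yl}-5-hydroxy-2,3,6,7-tetrahydro-1-benzofuran-4(5H)-one | C/C(=C\CC[C@](C)(O[Si](C)(C)C(C)(C)C)[C@@H]1CC2=C(CC[C@@H](O)C2=O)O1)CC/C=C(\C)CO[Si](c1ccccc1)(c1ccccc1)C(C)(C)C | intermediate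
24 | (2S,5R)-2-[(2S,5E,9E)-2,11-dihydroxy-6,10-dimethylundeca-5,9-dien-2-yl]-5-hydroxy-2,3,6,7-tetrahydro-1-benzofuran-4(5H)-one | C/C(=C\CC[C@](C)(O)[C@@H]1CC2=C(CC[C@@H](O)C2=O)O1)CC/C=C(\C)CO | intermediate
25 | (2E,6E,10S)-10-hydroxy-10-[(2S,5R)-5-hydroxy-4-oxo-2,3,4,5,6,7-hexahydro-1-benzofuran-2-yl]-2,6-dimethylundeca-2,6-dienal | C/C(=C\CC[C@](C)(O)[C@@H]1CC2=C(CC[C@@H](O)C2=O)O1)CC/C=C(\C)C=O | intermediate
26 | (2E,6E,10S)-10-hydroxy-10-[(2S,5R)-5-hydroxy-4-oxo-2,3,4,5,6,7-hexahydro-1-benzofuran-2-yl]-2,6-dimethylundeca-2,6-dienoic acid | C/C(=C\CC[C@](C)(O)[C@@H]1CC2=C(CC[C@@H](O)C2=O)O1)CC/C=C(\C)C(=O)O | target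

Total step count: 18
Longest linear sequence: 18 steps, from nerol 1 to 26 (7 and 17 are purchased).

Steps most likely to fail

Step 14. The epoxide opening next to the quaternary centre may be slow, and during it the silyl group may pass from O1' to the adjacent C2 lithium alkoxide; the freed tertiary hydroxyl would then close a six-membered ether in the acid stage. The fallback removes the cause by changing the cap to an acetal, which cannot migrate. It sets out from 15, which is treated with chloromethyl methyl ether and i-Pr2NEt (CH2Cl2, 40 °C) to give the methoxymethyl-capped epoxide F1. F1 is opened by lithiated diene 18 (THF–HMPA, −78 °C to rt, now permissible) and the adduct is treated with 1 M aq. HCl as in step 14 to give the methoxymethyl-capped bicyclic vinylogous ester F2. Me2BBr (CH2Cl2, −78 °C) cleaves the acetal to the tertiary alcohol F3, and TBSOTf with 2,6-lutidine brings the material back to 21.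

Step 15. Oxygen transfer to an enolate whose only stereocentres are remote may show poor facial selectivity, so that both C5 epimers form. The fallback gives up reagent control and corrects the configuration afterwards. It sets out from 21, which is hydroxylated with LiN(i-Pr)2 and racemic 3-phenyl-2-(phenylsulfonyl)oxaziridine; 23 is separated by chromatography from its (5S)-epimer F4. F4 is inverted by a Mitsunobu reaction (4-nitrobenzoic acid, PPh3, diisopropyl azodicarboxylate, THF, 0 °C) to the (5R)-4-nitrobenzoate F5, and methanolysis (K2CO3, MeOH, 0 °C) returns 23.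

Step 16. Cleavage of the hindered tertiary silyl ether may be slow, so that the α-hydroxy ketone is exposed to fluoride for a long time and degrades by enolisation, air oxidation or aromatisation. The fallback removes the silyl groups before the ketol exists. It sets out from 21, which is heated with Bu4NF (THF, 50 °C) to give the desilylated diol F6; its trianion (LiN(i-Pr)2, 3.3 equiv, THF, −78 °C) is hydroxylated with the oxaziridine of step 15 and arrives directly at 24.

Further compounds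
F1 | step 14 | (2S)-2-[(2S,5E,9E)-11-[(tert-butyldiphenylsilyl)oxy]-2-(methoxymethoxy)-6,10-dimethylundeca-5,9-dien-2-yl]oxirane | C/C(=C\CC[C@](C)(OCOC)[C@@H]1CO1)CC/C=C(\C)CO[Si](c1ccccc1)(c1ccccc1)C(C)(C)C
F2 | step 14 | (2S)-2-[(2S,5E,9E)-11-[(tert-butyldiphenylsilyl)oxy]-2-(methoxymethoxy)-6,10-dimethylundeca-5,9-dien-2-yl]-2,3,6,7-tetrahydro-1-benzofuran-4(5H)-one | C/C(=C\CC[C@](C)(OCOC)[C@@H]1CC2=C(CCCC2=O)O1)CC/C=C(\C)CO[Si](c1ccccc1)(c1ccccc1)C(C)(C)C
F3 | step 14 | (2S)-2-[(2S,5E,9E)-11-[(tert-butyldiphenylsilyl)oxy]-2-hydroxy-6,10-dimethylundeca-5,9-dien-2-yl]-2,3,6,7-tetrahydro-1-benzofuran-4(5H)-one | C/C(=C\CC[C@](C)(O)[C@@H]1CC2=C(CCCC2=O)O1)CC/C=C(\C)CO[Si](c1ccccc1)(c1ccccc1)C(C)(C)C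
F4 | step 15 | (2S,5S)-2-{(2S,5E,9E)-2-[(tert-butyldimethylsilyl)oxy]-11-[(tert-butyldiphenylsilyl)oxy]-6,10-dimethylundeca-5,9-dien-2-yl}-5-hydroxy-2,3,6,7-tetrahydro-1-benzofuran-4(5H)-one | C/C(=C\CC[C@](C)(O[Si](C)(C)C(C)(C)C)[C@@H]1CC2=C(CC[C@H](O)C2=O)O1)CC/C=C(\C)CO[Si](c1ccccc1)(c1ccccc1)C(C)(C)C
F5 | step 15 | (2S,5R)-2-{(2S,5E,9E)-2-[(tert-butyldimethylsilyl)oxy]-11-[(tert-butyldiphenylsilyl)oxy]-6,10-dimethylundeca-5,9-dien-2-yl}-4-oxo-2,3,4,5,6,7-hexahydro-1-benzofuran-5-yl 4-nitrobenzoate | C/C(=C\CC[C@](C)(O[Si](C)(C)C(C)(C)C)[C@@H]1CC2=C(CC[C@@H](OC(=O)c3ccc(cc3)[N+](=O)[O-])C2=O)O1)CC/C=C(\C)CO[Si](c1ccccc1)(c1ccccc1)C(C)(C)C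
F6 | step 16 | (2S)-2-[(2S,5E,9E)-2,11-dihydroxy-6,10-dimethylundeca-5,9-dien-2-yl]-2,3,6,7-tetrahydro-1-benzofuran-4(5H)-one | C/C(=C\CC[C@](C)(O)[C@@H]1CC2=C(CCCC2=O)O1)CC/C=C(\C)CO
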